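Retrosynthesis (labdane numbering): cut C12–C13 (B-alkyl Suzuki–Miyaura) and C9–C11 (Stille) to reach a 6β-acetoxy-8-methyl C8=C9 enol triflate. Strip ring B back to the bare trans-decal-6-one, then re-join C3 to C5. Ring A becomes a five-membered ring (C1, C2, C3, C5, C10) carrying a C3–C4–C5 cyclopropane. Finally cut C5–C3/C5–C4 (carbenoid) and C10–C1 (conjugate addition).
Forward: ring B is bought as 3-methylcyclohexenone and the homoprenyl group is added at C10. A C5 keto-carbenoid closes the five-membered ring and the cyclopropane on the prenyl C3=C4 bond. Reductive scission of C3–C5 expands the five-membered ring to ring A; ring B is then oxidised and the side chain joined.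
Enabling feature: C5 lies between the quaternary C4 (gem-dimethyl) and the oxygenated C6. C4 can therefore be delivered as the apex of a temporary cyclopropane conjugated with a C6 ketone, and the ketone that triggers the strain-releasing cleavage stays as the C6 oxygen of the target.
Stereochemistry: C10 comes from the chiral copper–carbene catalyst. C5 comes from α-face protonation of the C5=C6 enolate (trans-decalin). C6 comes from α-face hydride delivery, opposite to the axial C10 and C4β methyl groups.

Key step: step 4

Remark: labdane numbering (C1–C10 decalin, C11–C16 side chain) is used for all intermediates. It is assumed that the enantiomer of the carbene ligand in step 1 is picked according to its known sense of induction, so that C10 forms as drawn.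

Step 1
Reactants: 1 3-methylcyclohex-2-en-1-one; 2 5-bromo-2-methylpent-2-ene
Product: 5 (S)-trimethyl{[3-methyl-3-(4-methylpent-3-en-1-yl)cyclohex-1-en-1-yl]oxy}silane, via homoprenylmagnesium bromide 3 (not isolated), via bromomagnesium enolate 4 (not isolated)
Conditions: Mg, Et2O, reflux (2 → 3); 1, Cu(OTf)2 (3 mol %), chiral 1-(1-hydroxy-4-methylpentan-2-yl)-3-mesityl-4,5-dihydroimidazolium hexafluorophosphate (carbene precursor, 4 mol %), Et2O, −30 °C; Me3SiCl, Et3N, DMPU, −30 °C → rt
Reagents that add atoms: chlorotrimethylsilane, C[Si](C)(C)Cl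
Why: Copper-catalysed asymmetric conjugate addition of a Grignard reagent to a β-methyl cyclic enone under a chiral N-heterocyclic carbene ligand is an established route to all-carbon quaternary centres, the ligand selecting the enone face so that C10 forms as (S), and silylation freezes the enolate at C5=C6, the hindered side that deprotonation could not reach.

Step 2
Reactants: 5 (S)-trimethyl{[3-methyl-3-(4-methylpent-3-en-1-yl)cyclohex-1-en-1-yl]oxy}silane
Product: 8 (3S)-2-diazo-3-methyl-3-(4-methylpent-3-en-1-yl)cyclohexan-1-one, via lithium enolate 6 (not isolated), via trifluoroacetyl ketone 7 (not isolated)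
Conditions: MeLi, THF, 0 °C; CF3CO2CH2CF3, −78 °C; then MsN3, Et3N, H2O, MeCN, rt
Reagents that add atoms: methanesulfonyl azide, CS(=O)(=O)N=[N+]=[N-]
Why: Methyllithium releases the C5=C6 lithium enolate 6 without equilibration, C-trifluoroacetylation makes C5 acidic enough for Regitz-type (detrifluoroacetylative) diazo transfer, and the stereocentre C10 is not involved.

Step 3
Reactants: 8 (3S)-2-diazo-3-methyl-3-(4-methylpent-3-en-1-yl)cyclohexan-1-one
Product: 9 tricyclic cyclopropyl ketone (ring B cyclohexanone fused at C5–C10 to the cyclopentane C1-C2-C3-C5-C10 that bears the C3–C4–C5 gem-dimethylcyclopropane; 10β-methyl; C4 β; C1 and C3 α)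
Conditions: Rh2(OAc)4 (1 mol %), CH2Cl2, slow addition, rt
Reagents that add atoms: none
Why: Intramolecular cyclopropanation of the electron-rich C3=C4 bond by the rhodium keto-carbenoid at C5 closes the five-membered ring (C1, C2, C3, C5, C10) and the cyclopropane (C3, C4, C5) in one step, the three-atom tether allowing only the cis-fused bicyclo[3.1.0]hexane with C1 and C3 on the α face and C4 on the β face next to the C10 methyl group, while the quaternary C10 excludes a competing 1,2-hydride shift.

Step 4
Reactants: 9 tricyclic cyclopropyl ketone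
Product: 11 4,4,10β-trimethyl-5α-decalin-6-one (trans-decalone), via lithium enolate 10 (not isolated)
Conditions: Li (4 equiv), NH3(l)/THF, −78 → −33 °C; then solid NH4Cl
Reagents that add atoms: none
Why: Two single-electron transfers from lithium to the C6 carbonyl give a ketyl radical anion that releases the cyclopropane strain by breaking the C3–C5 bond, the zero-atom bridge of the bicyclo[3.1.0]hexane; the C3 radical is reduced and protonated by ammonia, and the C5=C6 lithium enolate 10 is protonated on quench. The closest known reaction type is the dissolving-metal cleavage of conjugated cyclopropyl ketones, whose regiochemistry follows the overlap of the breaking bond with the carbonyl π system. No carbon–carbon bond is closed: ring A (C1, C2, C3, C4, C5, C10) arises because loss of the C3–C5 bond merges the five-membered ring (C1, C2, C3, C5, C10) with the three-membered ring (C3, C4, C5), so that C4 with its two methyl groups is inserted between C3 and C5. The selectivity needed is C3–C5 over C4–C5 cleavage: in the only unstrained chair of ring B the C3–C5 bond is axial-like and should stand nearly perpendicular to the carbonyl plane, whereas C4–C5 is equatorial-like and lies close to that plane, and C3–C5 cleavage also leads to the secondary rather than the tertiary carbanion. The new stereocentre C5 is set by protonation of enolate 10 from the α face, opposite to the axial C10 and C4β methyl groups, which also gives the thermodynamic trans-decalone, so a brief NaOMe/MeOH equilibration would correct any cis isomer. The enolate shields C6 from over-reduction and C10 is untouched.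

Step 5
Reactants: 11 4,4,10β-trimethyl-5α-decalin-6-one
Product: 12 4,4,10β-trimethyl-5α-decal-7-en-6-one
Conditions: IBX, DMSO, 70 °C
Reagents that add atoms: none
Why: IBX-mediated dehydrogenation of a ketone through its enol can only introduce the C7=C8 double bond, because C5 is flanked by the quaternary C4 and C10, and the trans ring fusion is the thermodynamic one under the conditions.

Step 6
Reactants: 12 4,4,10β-trimethyl-5α-decal-7-en-6-one
Product: 13 4,4,8,10β-tetramethyl-6-(trimethylsilyloxy)-5α-decal-6-ene (C8 epimers)
Conditions: Me2CuLi (from MeLi, CuI), Me3SiCl, Et2O/THF, −78 °C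
Reagents that add atoms: lithium dimethylcuprate, [Li+].C[Cu-]C; chlorotrimethylsilane, C[Si](C)(C)Cl
Why: Lithium dialkylcuprate 1,4-addition accelerated by Me3SiCl places the methyl group on the unhindered β-carbon C8 and traps the C6=C7 enolate, and the configuration at C8 is of no consequence since C8 becomes trigonal in step 7.

Step 7
Reactants: 13 4,4,8,10β-tetramethyl-6-(trimethylsilyloxy)-5α-decal-6-ene
Product: 14 4,4,8,10β-tetramethyl-5α-decal-7-en-6-one
Conditions: Pd(OAc)2 (1 equiv), MeCN, rt
Reagents that add atoms: none
Why: In the Saegusa–Ito oxidation, palladation of the silyl enol ether at C7 and β-hydride elimination of H8 regenerate the enone, now carrying the C8 methyl group.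

Step 8
Reactants: 14 4,4,8,10β-tetramethyl-5α-decal-7-en-6-one
Product: 15 4,4,8,10β-tetramethyl-5α-decal-7-ene-6,9-dione
Conditions: Pd(OH)2 on carbon (5 mol %), t-BuOOH, K2CO3, CH2Cl2, 4 °C → rt
Reagents that add atoms: tert-butyl hydroperoxide, CC(C)(C)OO
Why: Radical allylic (γ) C–H oxidation of an α,β-enone to the 1,4-enedione, the reaction that turns isophorone-type enones into their 4-oxo derivatives, should attack the ring methylene C9, whose axial hydrogen is aligned with the enone π system, in preference to the C8 methyl group.

Step 9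
Reactants: 15 4,4,8,10β-tetramethyl-5α-decal-7-ene-6,9-dione
Product: 16 6β-hydroxy-4,4,8,10β-tetramethyl-5α-decal-7-en-9-one
Conditions: NaBH4, CeCl3·7H2O, MeOH, −78 °C
Reagents that add atoms: none
Why: Luche 1,2-reduction should select the C6 carbonyl, since C9 is shielded by the quaternary C10 and the C8 methyl group, and hydride arrives from the α face opposite to the axial C10 and C4β methyl groups, which sets the 6β (axial) alcohol.

Step 10
Reactants: 16 6β-hydroxy-4,4,8,10β-tetramethyl-5α-decal-7-en-9-one
Product: 17 6β-acetoxy-4,4,8,10β-tetramethyl-5α-decal-7-en-9-one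
Conditions: Ac2O, DMAP, Et3N, CH2Cl2, rt → 40 °C
Reagents that add atoms: acetic anhydride, CC(=O)OC(C)=O
Why: DMAP-catalysed acylation esterifies the hindered axial alcohol with retention at C6.

Step 11
Reactants: 17 6β-acetoxy-4,4,8,10β-tetramethyl-5α-decal-7-en-9-one
Product: 19 6β-acetoxy-4,4,8,10β-tetramethyl-5α-decal-8-en-9-yl trifluoromethanesulfonate, via lithium enolate 18 (not isolated)
Conditions: LiBH(s-Bu)3 (L-Selectride), THF, −78 °C; then N-(5-chloropyridin-2-yl)bis(trifluoromethanesulfonyl)imide, −78 → 0 °C
Reagents that add atoms: N-(5-chloropyridin-2-yl)bis(trifluoromethanesulfonyl)imide, O=S(=O)(N(c1ccc(Cl)cn1)S(=O)(=O)C(F)(F)F)C(F)(F)F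
Why: Conjugate (1,4-) reduction of an α-methyl enone that is unsubstituted at the β-carbon by the bulky borohydride delivers hydride to C7 and gives the tetrasubstituted C8=C9 enolate 18 regiospecifically, O-triflation fixes it as the future C8=C9 double bond, and the cold, short exposure should spare the acetate.

Step 12
Reactants: 19 6β-acetoxy-4,4,8,10β-tetramethyl-5α-decal-8-en-9-yl trifluoromethanesulfonate; 20 tributyl(vinyl)stannane
Product: 21 6β-acetoxy-4,4,8,10β-tetramethyl-9-vinyl-5α-decal-8-ene
Conditions: Pd(PPh3)4 (5 mol %), LiCl, THF, reflux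
Reagents that add atoms: none
Why: Stille coupling of a hindered cyclohexenyl triflate with a vinylstannane in the presence of LiCl, well known for 2,6,6-trisubstituted cyclohexenyl triflates, forms C9–C11 with the double bond held in place, and the homoallylic acetate cannot ionise to a π-allyl complex.

Step 13
Reactants: 21 6β-acetoxy-4,4,8,10β-tetramethyl-9-vinyl-5α-decal-8-ene; 22 4-bromofuran-2(5H)-one
Product: 24 6β-acetoxylabda-8,13-dien-15,16-olide (target), via B-alkyl-9-BBN borane 23 (not isolated)
Conditions: 9-BBN-H, THF, 0 °C → rt; then 22, PdCl2(dppf) (5 mol %), AsPh3, Cs2CO3, DMF/H2O, rt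
Reagents that add atoms: none
Why: 9-BBN-H hydroborates only the monosubstituted C11=C12 bond at its terminus, and B-alkyl Suzuki–Miyaura coupling of borane 23 with the β-bromobutenolide forms C12–C13 under mild carbonate conditions that the acetate and the lactone should survive, with no stereocentre touched.

Compound list
1 | 3-methylcyclohex-2-en-1-one | CC1=CC(=O)CCC1 | starting material
2 | 5-bromo-2-methylpent-2-ene | CC(C)=CCCBr | starting material
3 | (4-methylpent-3-en-1-yl)magnesium bromide | CC(C)=CCC[Mg]Br | intermediate
4 | bromomagnesium C5=C6 enolate of (S)-3-methyl-3-(4-methylpent-3-en-1-yl)cyclohexanone | Br[Mg]OC1=C[C@](C)(CCC=C(C)C)CCC1 | intermediate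
5 | (S)-trimethyl{[3-methyl-3-(4-methylpent-3-en-1-yl)cyclohex-1-en-1-yl]oxy}silane | C[Si](C)(C)OC1=C[C@](C)(CCC=C(C)C)CCC1 | intermediate
6 | lithium C5=C6 enolate of (S)-3-methyl-3-(4-methylpent-3-en-1-yl)cyclohexanone | [Li]OC1=C[C@](C)(CCC=C(C)C)CCC1 | intermediate
7 | (3S)-3-methyl-3-(4-methylpent-3-en-1-yl)-2-(trifluoroacetyl)cyclohexan-1-one (C5 epimers, enolised) | O=C1CCC[C@@](C)(CCC=C(C)C)C1C(=O)C(F)(F)F | intermediate
8 | (3S)-2-diazo-3-methyl-3-(4-methylpent-3-en-1-yl)cyclohexan-1-one | O=C1CCC[C@@](C)(CCC=C(C)C)C1=[N+]=[N-] | intermediate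
9 | tricyclic cyclopropyl ketone: C6 cyclohexanone fused at C5–C10 to the cyclopentane C1-C2-C3-C5-C10, C3–C4–C5 gem-dimethylcyclopropane, 10β-methyl, C4 β, C1 and C3 α | O=C1CCC[C@@]2(C)CC[C@@H]3C(C)(C)[C@]123 | intermediate
10 | lithium C5=C6 enolate of 11 | [Li]OC1=C2C(C)(C)CCC[C@]2(C)CCC1 | intermediate
11 | 4,4,10β-trimethyl-5α-decalin-6-one | O=C1CCC[C@@]2(C)CCCC(C)(C)[C@H]12 | intermediate
12 | 4,4,10β-trimethyl-5α-decal-7-en-6-one | O=C1C=CC[C@@]2(C)CCCC(C)(C)[C@H]12 | intermediate
13 | 4,4,8,10β-tetramethyl-6-(trimethylsilyloxy)-5α-decal-6-ene (C8 epimers) | C[Si](C)(C)OC1=CC(C)C[C@@]2(C)CCCC(C)(C)[C@H]12 | intermediate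
14 | 4,4,8,10β-tetramethyl-5α-decal-7-en-6-one | O=C1C=C(C)C[C@@]2(C)CCCC(C)(C)[C@H]12 | intermediate
15 | 4,4,8,10β-tetramethyl-5α-decal-7-ene-6,9-dione | O=C1C=C(C)C(=O)[C@@]2(C)CCCC(C)(C)[C@H]12 | intermediate
16 | 6β-hydroxy-4,4,8,10β-tetramethyl-5α-decal-7-en-9-one | O[C@@H]1C=C(C)C(=O)[C@@]2(C)CCCC(C)(C)[C@H]12 | intermediate
17 | 6β-acetoxy-4,4,8,10β-tetramethyl-5α-decal-7-en-9-one | CC(=O)O[C@@H]1C=C(C)C(=O)[C@@]2(C)CCCC(C)(C)[C@H]12 | intermediate
18 | lithium C8=C9 enolate of the 7,8-dihydro ketone of 17 | CC(=O)O[C@@H]1CC(C)=C(O[Li])[C@@]2(C)CCCC(C)(C)[C@H]12 | intermediate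
19 | 6β-acetoxy-4,4,8,10β-tetramethyl-5α-decal-8-en-9-yl trifluoromethanesulfonate | CC(=O)O[C@@H]1CC(C)=C(OS(=O)(=O)C(F)(F)F)[C@@]2(C)CCCC(C)(C)[C@H]12 | intermediate
20 | tributyl(vinyl)stannane | C=C[Sn](CCCC)(CCCC)CCCC | starting material
21 | 6β-acetoxy-4,4,8,10β-tetramethyl-9-vinyl-5α-decal-8-ene | CC(=O)O[C@@H]1CC(C)=C(C=C)[C@@]2(C)CCCC(C)(C)[C@H]12 | intermediate
22 | 4-bromofuran-2(5H)-one | O=C1C=C(Br)CO1 | starting material
23 | C12 B-alkyl-9-borabicyclo[3.3.1]nonane from 21 | CC(=O)O[C@@H]1CC(C)=C(CCB3C4CCCC3CCC4)[C@@]2(C)CCCC(C)(C)[C@H]12 | intermediate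
24 | 6β-acetoxylabda-8,13-dien-15,16-olide | CC(=O)O[C@@H]1CC(C)=C(CCC2=CC(=O)OC2)[C@@]2(C)CCCC(C)(C)[C@H]12 | target

Total step count: 13. Longest linear sequence: 13 steps (from 1).

Steps most likely to fail

Step 4. Electron transfer may break the C4–C5 bond, which gives the tertiary radical, instead of C3–C5, or it may reduce the carbonyl group further. The fallback sets out from 9 and comes back at 11. It replaces electron transfer by a polar homoconjugate substitution. Sodium benzeneselenolate (PhSeSePh, NaBH4, EtOH/DMF, heat) can attack only C3, because C4 is quaternary. It displaces the C5 enolate with inversion and should give 3β-(phenylselanyl)-4,4,10β-trimethyl-5α-decalin-6-one F1. Radical deselenation with Bu3SnH and AIBN in toluene then replaces selenium by hydrogen and gives 11. Ring A still arises from the five-membered ring by loss of the C3–C5 bond.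

Step 2. C-acylation at the neopentyl C5 may be slower than proton transfer. That would move the enolate to C7 and place the diazo group on the wrong carbon. The fallback sets out from 5 and comes back at 9. It builds the cyclopropane without a carbene.
- N-Iodosuccinimide in THF converts 5 regiospecifically into (3S)-2-iodo-3-methyl-3-(4-methylpent-3-en-1-yl)cyclohexan-1-one F2.
- Iodine-atom-transfer radical cyclisation ((Bu3Sn)2, light, benzene) joins C5 to C3 in the 5-exo mode and should give the hydrindanone with a 2-iodopropan-2-yl group on C3, F3.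
- DBU (or KOt-Bu) forms the C5 enolate, which closes the C4–C5 bond by 1,3-elimination of HI and gives 9.

Step 8. Hydrogen abstraction at the neopentyl C9, γ to an electron-poor enone, may be slow, and the C8 methyl group may be attacked instead. The fallback sets out from 14 and comes back at 17, so it also avoids having to differentiate two carbonyl groups in step 9.
- Luche reduction of 14 (α-face hydride) should give 6β-hydroxy-4,4,8,10β-tetramethyl-5α-decal-7-ene F4.
- Ac2O and DMAP give 6β-acetoxy-4,4,8,10β-tetramethyl-5α-decal-7-ene F5.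
- The now electron-rich trisubstituted alkene is oxidised at the ring allylic methylene C9 with CrO3·3,5-dimethylpyrazole in CH2Cl2 at −20 °C to give enone 17.

Further compounds
F1 | step 4 | 3β-(phenylselanyl)-4,4,10β-trimethyl-5α-decalin-6-one | O=C1CCC[C@@]2(C)CC[C@H]([Se]c3ccccc3)C(C)(C)[C@H]12
F2 | step 2 | (3S)-2-iodo-3-methyl-3-(4-methylpent-3-en-1-yl)cyclohexan-1-one (C5 epimers) | O=C1CCC[C@@](C)(CCC=C(C)C)C1I
F3 | step 2 | 10β-methylhydrindan-6-one (rings C1-C2-C3-C5-C10 and C5–C10) with a 2-iodopropan-2-yl group on C3, C3 configured as in 9, C5 epimerisable | O=C1CCC[C@@]2(C)CC[C@H](C(C)(C)I)C12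
F4 | step 8 | 6β-hydroxy-4,4,8,10β-tetramethyl-5α-decal-7-ene | O[C@@H]1C=C(C)C[C@@]2(C)CCCC(C)(C)[C@H]12
F5 | step 8 | 6β-acetoxy-4,4,8,10β-tetramethyl-5α-decal-7-ene | CC(=O)O[C@@H]1C=C(C)C[C@@]2(C)CCCC(C)(C)[C@H]12
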